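Ring A is cut at C7–C8 and C4a–C5 into two three-carbon pieces. C8, C8a and C4a, with the C8 methoxyl and the future C4 as an ester, come from methyl 4-methoxyacetoacetate as its 1,3-bis(silyloxy)diene; C7, C6 and C5 come from 3-ethoxyacryloyl chloride. One formal (3+3) cycloaromatisation forms both bonds and gives methyl 2,4-dihydroxy-3-methoxybenzoate, so the contiguous O1, C8-OMe and O7 pattern of ring A is exploited directly. The chelated C8a hydroxyl is saved for ring C, the free C7 hydroxyl is prenylated, and an arylacetic acid dianion condensation followed by one-carbon insertion builds the pyranone.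

Key step: step 3

Remark: silyl enol ethers 2 and 3 are taken as the mixtures of geometric isomers that silylation gives (one isomer of 3 is written); this geometry disappears on aromatisation in step 3.

Step 1
Reactants: 1 methyl 4-methoxyacetoacetate
Product: 2 methyl 4-methoxy-3-(trimethylsilyloxy)but-2-enoate
Conditions: Me3SiCl, Et3N, toluene, 20 °C; filtration, concentration
Reagents that add atoms: chlorotrimethylsilane, C[Si](C)(C)Cl
Why: Amine-mediated O-silylation of the enol of a β-keto ester (silyl enol ether formation) is routine for acetoacetates, and the γ-methoxy group is a spectator.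

Step 2
Reactants: 2 methyl 4-methoxy-3-(trimethylsilyloxy)but-2-enoate
Product: 3 1,4-dimethoxy-1,3-bis(trimethylsilyloxy)buta-1,3-diene
Conditions: LiN(iPr)2, THF, −78 °C; then Me3SiCl, −78 → 20 °C; hexane, filtration under argon, used crude
Reagents that add atoms: chlorotrimethylsilane, C[Si](C)(C)Cl
Why: With the enol oxygen capped, the lithium amide removes a γ-proton of the vinylogous ester and the dienolate is trapped on the ester oxygen (silyl ketene acetal formation), the standard two-stage route to 1,3-bis(silyloxy)-1,3-dienes.

Step 3
Reactants: 3 1,4-dimethoxy-1,3-bis(trimethylsilyloxy)buta-1,3-diene; 4 (E)-3-ethoxyacryloyl chloride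
Product: 7 methyl 2,4-dihydroxy-3-methoxybenzoate, via silyl enol ether 5 (not isolated), via cyclohexenedione tautomer 6 (not isolated)
Conditions: 3 (1.3 equiv), 4, CH2Cl2, −78 → 20 °C; then TiCl4 (1.1 equiv), −78 → 20 °C; aq. HCl work-up
Reagents that add atoms: none
Why: The methoxy-bearing terminus of diene 3, its most nucleophilic carbon, is first acylated by the acid chloride carbon of 4 without Lewis acid (C7–C8 bond, loss of Me3SiCl) to give the masked 3,5-dioxo ester 5, whose remaining silyl enol ether keeps the ester-bearing carbon nucleophilic; TiCl4 then chelates the dicarbonyl unit and activates the β-ethoxy enone, the central carbon adds to the β-carbon (C4a–C5 bond), ethoxide is expelled, and the cyclohexenedione 6 enolises to arene 7. The closest known reaction type is the TiCl4-mediated formal (3+3) cyclisation of 1,3-bis(silyloxy)-1,3-dienes with 1,3-dielectrophiles such as β-alkoxy enones and masked β-oxo acid chlorides, which gives salicylates and resorcylates; mechanistically it is a Mukaiyama-type C-acylation followed by an intramolecular Mukaiyama–Michael addition–elimination. Ring A is closed in a 6-endo-trig mode, since both carbons of the attacked enone double bond end up in the ring. No stereocentre is set: the sp3 centres that appear transiently at C8, C4a and C5 are erased on aromatisation, as is the diene geometry. The step needs acylation before conjugate attack (the opposite order would lead to the 2,6-dihydroxy regioisomer) and closure through carbon, not oxygen (which would lead to a 4-pyranone). The first is secured by letting the acyl chloride carbon, far more electrophilic than the alkoxy-deactivated β-carbon, react before any TiCl4 is present, and the second by the retained silyl enol ether and the titanium chelate that holds its carbon next to the β-position.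

Step 4
Reactants: 7 methyl 2,4-dihydroxy-3-methoxybenzoate; 8 prenyl bromide
Product: 9 methyl 2-hydroxy-3-methoxy-4-(3-methylbut-2-enyloxy)benzoate
Conditions: 8 (1.05 equiv), K2CO3 (1.1 equiv), acetone, 20 → 45 °C
Reagents that add atoms: none
Why: Williamson etherification with one equivalent of mild base should occur at the more acidic 4-hydroxyl para to the ester, because the 2-hydroxyl is held in a hydrogen bond to the ester carbonyl and is flanked by two ortho substituents.

Step 5
Reactants: 9 methyl 2-hydroxy-3-methoxy-4-(3-methylbut-2-enyloxy)benzoate; 10 4-methoxyphenylacetic acid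
Product: 13 1-[2-hydroxy-3-methoxy-4-(3-methylbut-2-enyloxy)phenyl]-2-(4-methoxyphenyl)ethan-1-one, via dilithium enediolate 11 (not isolated), via β-keto acid 12 (not isolated)
Conditions: 10 (1.5 equiv), LiN(SiMe3)2 (4.5 equiv in all), THF, −78 → 20 °C; then 1 M HCl, 20 °C
Reagents that add atoms: none
Why: The dilithium enediolate 11 of the arylacetic acid (an Ivanov-type reagent) should C-acylate with the methyl ester of 9, present as its lithium phenoxide, in a crossed Claisen condensation, and the β-keto acid 12 released on acidification loses CO2 spontaneously to give the benzyl ketone, while the prenyl ether is inert to amide base and to brief dilute acid.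

Step 6
Reactants: 13 1-[2-hydroxy-3-methoxy-4-(3-methylbut-2-enyloxy)phenyl]-2-(4-methoxyphenyl)ethan-1-one
Product: 15 8-methoxy-3-(4-methoxyphenyl)-7-(3-methylbut-2-enyloxy)-4H-chromen-4-one, via enaminone 14 (not isolated)
Conditions: Me2NCH(OMe)2 (3 equiv), THF, 65 °C
Reagents that add atoms: N,N-dimethylformamide dimethyl acetal, COC(OC)N(C)C
Why: Condensation of the doubly activated methylene with the amide acetal gives enaminone 14, and intramolecular oxa-Michael addition of the 2-hydroxyl with loss of dimethylamine closes ring C (the standard deoxybenzoin route to isoflavones) under neutral conditions that spare the prenyl ether.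

Compound list
1 | methyl 4-methoxyacetoacetate (methyl 4-methoxy-3-oxobutanoate) | COCC(=O)CC(=O)OC | starting material
2 | methyl 4-methoxy-3-(trimethylsilyloxy)but-2-enoate (mixture of geometric isomers) | COCC(O[Si](C)(C)C)=CC(=O)OC | intermediate
3 | 1,4-dimethoxy-1,3-bis(trimethylsilyloxy)buta-1,3-diene (written as the 1Z,3E isomer; mixture used) | CO/C=C(O[Si](C)(C)C)\C=C(\OC)O[Si](C)(C)C | intermediate
4 | (E)-3-ethoxyacryloyl chloride | CCO/C=C/C(=O)Cl | starting material
5 | methyl (6E)-7-ethoxy-4-methoxy-5-oxo-3-(trimethylsilyloxy)hepta-2,6-dienoate (racemic at C4; formed in the flask) | CCO/C=C/C(=O)C(OC)C(O[Si](C)(C)C)=CC(=O)OC | intermediate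
6 | methyl 3-methoxy-2,4-dioxocyclohex-5-ene-1-carboxylate (keto tautomer of 7; formed in the flask, no defined configuration) | COC(=O)C1C=CC(=O)C(OC)C1=O | intermediate
7 | methyl 2,4-dihydroxy-3-methoxybenzoate | COC(=O)c1ccc(O)c(OC)c1O | intermediate
8 | prenyl bromide (1-bromo-3-methylbut-2-ene) | CC(C)=CCBr | starting material
9 | methyl 2-hydroxy-3-methoxy-4-(3-methylbut-2-enyloxy)benzoate | COC(=O)c1ccc(OCC=C(C)C)c(OC)c1O | intermediate
10 | 4-methoxyphenylacetic acid | COc1ccc(CC(=O)O)cc1 | starting material
11 | dilithium enediolate of 4-methoxyphenylacetic acid (formed in the flask) | [Li+].[Li+].COc1ccc(C=C([O-])[O-])cc1 | intermediate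
12 | 3-[2-hydroxy-3-methoxy-4-(3-methylbut-2-enyloxy)phenyl]-2-(4-methoxyphenyl)-3-oxopropanoic acid (racemic; lithium salt until acidification) | COc1ccc(C(C(=O)O)C(=O)c2ccc(OCC=C(C)C)c(OC)c2O)cc1 | intermediate
13 | 1-[2-hydroxy-3-methoxy-4-(3-methylbut-2-enyloxy)phenyl]-2-(4-methoxyphenyl)ethan-1-one | COc1ccc(CC(=O)c2ccc(OCC=C(C)C)c(OC)c2O)cc1 | intermediate
14 | 3-(dimethylamino)-1-[2-hydroxy-3-methoxy-4-(3-methylbut-2-enyloxy)phenyl]-2-(4-methoxyphenyl)prop-2-en-1-one (formed in the flask; geometry of no consequence) | COc1ccc(C(=CN(C)C)C(=O)c2ccc(OCC=C(C)C)c(OC)c2O)cc1 | intermediate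
15 | 8-methoxy-3-(4-methoxyphenyl)-7-(3-methylbut-2-enyloxy)-4H-chromen-4-one | COc1ccc(-c2coc3c(OC)c(OCC=C(C)C)ccc3c2=O)cc1 | target

Total step count: 6
Longest linear sequence: 6 steps (1 → 2 → 3 → 7 → 9 → 13 → 15)

Steps most likely to fail

Step 3. The pairing of a 4-methoxy diene with a β-alkoxyacryloyl chloride has no direct precedent. Conjugate attack at the β-carbon ahead of acylation, closure through oxygen, or Lewis-acid-induced decomposition of the acid chloride could each divert material. The fallback gives up the ring construction and sets out from 10. Friedel–Crafts acylation of commercial 2-methoxybenzene-1,3-diol (COc1c(O)cccc1O) with 10 in BF3·OEt2 at 85 °C should give 1-(2,4-dihydroxy-3-methoxyphenyl)-2-(4-methoxyphenyl)ethan-1-one F1; the two open ring positions are equivalent, so a single isomer is expected. Williamson prenylation of its unchelated 4-hydroxyl with 8 and K2CO3 in acetone then gives 13, where the route is rejoined and steps 1 to 5 are bypassed.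

Step 5. Deprotonation of the phenol turns 9 into a lithium phenoxide whose ester is a weak acceptor, so the enediolate may act only as a base and the acylation may stall. The fallback sets out from 9. Aminolysis with MeNH(OMe)·HCl and iPrMgCl in THF at −20 → 0 °C should give the Weinreb amide 2-hydroxy-N,3-dimethoxy-N-methyl-4-(3-methylbut-2-enyloxy)benzamide F2. Addition of excess 4-methoxybenzylmagnesium chloride (COc1ccc(C[Mg]Cl)cc1) in THF at 0 °C (Weinreb ketone synthesis, the chelated tetrahedral adduct preventing over-addition) then gives 13, where the route is rejoined.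

Step 4. Over-alkylation at the chelated 2-hydroxyl or C-prenylation of the ambident phenoxide could erode the mono-ether. The fallback sets out from 7 and uses a Mitsunobu etherification with 3-methylbut-2-en-1-ol (CC(C)=CCO), PPh3 and diisopropyl azodicarboxylate in THF at 0 → 20 °C. It proceeds through the neutral phenol, engages only the more acidic unchelated hydroxyl, cannot C-alkylate, and leads directly to 9; no new compound is made (F0).

Further compounds
F1 | step 3 | 1-(2,4-dihydroxy-3-methoxyphenyl)-2-(4-methoxyphenyl)ethan-1-one | COc1ccc(CC(=O)c2ccc(O)c(OC)c2O)cc1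
F2 | step 5 | 2-hydroxy-N,3-dimethoxy-N-methyl-4-(3-methylbut-2-enyloxy)benzamide | CON(C)C(=O)c1ccc(OCC=C(C)C)c(OC)c1O
F0 | step 4 | none | none
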